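**Plan**

1. The target is read as gallocatechin-(4α→8)-catechin-(4β→8)-ent-catechin: upper unit 2R,3S,4S (2,3-trans-3,4-trans), middle unit 2R,3S with the C4 aryl cis to O3, lower unit 2S,3R. The retrosynthesis cuts, in order, O1–C2 and C3–C4 of ring C of the gallocatechin unit (retro-hetero-Diels–Alder), the bond from C4 of that unit to C8 of the catechin unit, and the C4–C8 bond of the lower dimer.
2. Enabling feature: in the upper unit O1–C8a=C4a–C4 is a phenol oxygen ortho to a doubly benzylic carbon flanked by two phloroglucinol-type rings (its own ring A and ring A of the catechin unit), a latent o-quinone methide. Its C2–C3 edge is a trans-styrene whose oxygen can be carried as boron.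
3. Forward: benzylated ent-catechin and a bromine-capped epicatechin C4 electrophile give the 4β→8 dimer; oxidation and reduction at C3 turn the upper epicatechin unit into the 3,4-cis catechin unit.
4. Bromine–lithium exchange at C8 and addition to a salicylaldehyde give an o-hydroxybenzhydrol. Acid releases the o-quinone methide, which closes the last ring by [4+2] addition of an (E)-alkenylboronate; C–B oxidation and hydrogenolysis finish.
5. Stereochemistry: lower and middle units from (−)-catechin and (−)-epicatechin; interflavan C4 by attack anti to the 3α-hydroxyl; middle C3 by hydride attack opposite the 4-aryl group. Upper C2/C3 come from the (E)-alkene, C4 from the endo transition state, the absolute sense from a chiral phosphoric acid, and C3–O from retentive C–B oxidation.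

Key step: step 13

Assumption: (−)-catechin, (−)-epicatechin, 2,4,6-trihydroxybenzaldehyde, 3,4,5-tris(benzyloxy)benzaldehyde and bis[(pinacolato)boryl]methane are taken as purchasable.
Assumption: the enantiomer of the phosphoric acid that directs the alkene to the face of C4 that gives the 4S centre can be assigned by a model reaction.

**Route**

Step 1
Reactants: 1 (−)-catechin (ent-catechin, 2S,3R)
Product: 2 5,7,3',4'-tetra-O-benzyl-ent-catechin
Conditions: BnBr (4.4 equiv), K2CO3, DMF, 0 °C → rt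
Reagents that add atoms: benzyl bromide, BrCc1ccccc1
Why: Williamson etherification; the four phenols are deprotonated by K2CO3 and benzylated while the less acidic secondary alcohol stays free, and no stereocentre is touched.

Step 2
Reactants: 2 5,7,3',4'-tetra-O-benzyl-ent-catechin
Product: 3 3,5,7,3',4'-penta-O-benzyl-ent-catechin
Conditions: NaH, BnBr, Bu4NI (cat.), DMF, 0 °C → rt
Reagents that add atoms: benzyl bromide, BrCc1ccccc1
Why: Williamson etherification of the alkoxide caps O3, so that only the upper-unit hydroxyl is free in the later oxidation.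

Step 3
Reactants: 4 (−)-epicatechin (2R,3R)
Product: 5 5,7,3',4'-tetra-O-benzylepicatechin
Conditions: BnBr (4.4 equiv), K2CO3, DMF, 0 °C → rt
Reagents that add atoms: benzyl bromide, BrCc1ccccc1
Why: Williamson etherification of the four phenols, as in step 1, with the 3-hydroxyl left free.

Step 4
Reactants: 5 5,7,3',4'-tetra-O-benzylepicatechin
Product: 6 8-bromo-5,7,3',4'-tetra-O-benzylepicatechin
Conditions: N-bromosuccinimide (1.0 equiv), CH2Cl2, −78 °C → rt
Reagents that add atoms: N-bromosuccinimide, O=C1CCC(=O)N1Br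
Why: electrophilic aromatic bromination; C8 is the most nucleophilic position of ring A in 5,7-dialkoxyflavans, and the bromine later blocks self-condensation and serves as the lithiation handle.

Step 5
Reactants: 6 8-bromo-5,7,3',4'-tetra-O-benzylepicatechin
Product: 7 8-bromo-5,7,3',4'-tetra-O-benzyl-4β-(2-ethoxyethoxy)epicatechin
Conditions: DDQ (2,3-dichloro-5,6-dicyano-1,4-benzoquinone, 2 equiv), 2-ethoxyethanol, CH2Cl2, rt
Reagents that add atoms: 2-ethoxyethanol, CCOCCO
Why: oxidative benzylic C–H functionalisation; DDQ abstracts hydride from C4 to give the cation stabilised by ring A, which the alcohol traps trans to the 3-hydroxyl.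

Step 6
Reactants: 7 8-bromo-5,7,3',4'-tetra-O-benzyl-4β-(2-ethoxyethoxy)epicatechin; 3 3,5,7,3',4'-penta-O-benzyl-ent-catechin
Product: 8 [8-bromo-5,7,3',4'-tetra-O-benzylepicatechin]-(4β→8)-[3,5,7,3',4'-penta-O-benzyl-ent-catechin]
Conditions: 3 (3 equiv), Me3SiOTf (0.1 equiv), CH2Cl2, −78 °C
Reagents that add atoms: none
Why: Lewis-acid-promoted Friedel–Crafts coupling through the flavan-4-yl cation; the arene attacks C4 anti to the axial 3α-hydroxyl to give the 4β bond, C8 of 3 is more nucleophilic than C6, and the C8 bromine of 7 prevents oligomerisation.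

Step 7
Reactants: 8 [8-bromo-5,7,3',4'-tetra-O-benzylepicatechin]-(4β→8)-[3,5,7,3',4'-penta-O-benzyl-ent-catechin]
Product: 9 upper-unit 3-ketone of 8 (8-bromo-4β-aryl-5,7,3',4'-tetrakis(benzyloxy)flavan-3-one linked to C8 of penta-O-benzyl-ent-catechin)
Conditions: Dess–Martin periodinane (1,1,1-triacetoxy-1,1-dihydro-1,2-benziodoxol-3(1H)-one), pyridine, CH2Cl2, 0 °C → rt
Reagents that add atoms: none
Why: Dess–Martin oxidation of the only free hydroxyl to the flavan-3-one under buffered, non-enolising conditions, so that C2 and C4 are not epimerised.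

Step 8
Reactants: 9 upper-unit 3-ketone
Product: 10 [8-bromo-5,7,3',4'-tetra-O-benzylcatechin]-(4β→8)-[3,5,7,3',4'-penta-O-benzyl-ent-catechin]
Conditions: NaBH4, CeCl3·7H2O, THF/MeOH, −78 → −20 °C
Reagents that add atoms: none
Why: Luche-type carbonyl reduction; hydride should add axially from the α face, opposite the quasi-axial 4β-aryl group, so the new 3-hydroxyl is β (equatorial), trans to the 2-aryl and cis to the 4-aryl as in the target.

Step 9
Reactants: 10 [8-bromo-5,7,3',4'-tetra-O-benzylcatechin]-(4β→8)-[3,5,7,3',4'-penta-O-benzyl-ent-catechin]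
Product: 11 [8-bromo-3,5,7,3',4'-penta-O-benzylcatechin]-(4β→8)-[3,5,7,3',4'-penta-O-benzyl-ent-catechin]
Conditions: NaH, BnBr, Bu4NI (cat.), THF/DMF, 0 °C → rt
Reagents that add atoms: benzyl bromide, BrCc1ccccc1
Why: Williamson etherification removes the last acidic proton before the organolithium step.

Step 10
Reactants: 12 2,4,6-trihydroxybenzaldehyde
Product: 13 2,4-bis(benzyloxy)-6-hydroxybenzaldehyde
Conditions: BnBr (2.05 equiv), K2CO3 (2.1 equiv), DMF, rt
Reagents that add atoms: benzyl bromide, BrCc1ccccc1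
Why: selective Williamson etherification; the hydroxyl hydrogen-bonded to the formyl group is the least nucleophilic and stays free.

Step 11
Reactants: 14 3,4,5-tris(benzyloxy)benzaldehyde; 15 bis[(pinacolato)boryl]methane
Product: 17 pinacol (E)-2-[3,4,5-tris(benzyloxy)phenyl]ethenylboronate, via lithiated diborylmethane 16 (not isolated)
Conditions: lithium 2,2,6,6-tetramethylpiperidide (1.1 equiv), THF, 0 °C; then 14, −78 °C → rt
Reagents that add atoms: none
Why: boron–Wittig olefination; the α-boryl carbanion adds to the aldehyde and syn-elimination of a boron–oxygen unit gives the (E)-alkenylboronate.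

Step 12
Reactants: 11 [8-bromo-3,5,7,3',4'-penta-O-benzylcatechin]-(4β→8)-[3,5,7,3',4'-penta-O-benzyl-ent-catechin]; 13 2,4-bis(benzyloxy)-6-hydroxybenzaldehyde
Product: 20 o-hydroxybenzhydrol in which the C8 bromine of 11 is replaced by CH(OH)[2,4-bis(benzyloxy)-6-hydroxyphenyl] (both carbinol epimers), via 8-lithio dimer 18 (not isolated), via sodium phenoxide 19 (not isolated)
Conditions: (i) 11, t-BuLi (2.1 equiv), THF, −78 °C; (ii) 13 + NaH (1.0 equiv), THF, 0 °C, then added to (i), −78 → 0 °C; pH 7 buffer; Et3N-deactivated silica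
Reagents that add atoms: none
Why: bromine–lithium exchange followed by 1,2-addition of the aryllithium to the aldehyde, whose phenol is masked in the flask as its phenoxide; the carbinol centre forms as a mixture that is erased in the next step.

Step 13
Reactants: 20 o-hydroxybenzhydrol; 17 pinacol (E)-2-[3,4,5-tris(benzyloxy)phenyl]ethenylboronate
Product: 22 [5,7,3',4',5'-penta-O-benzyl-3-deoxy-3β-(pinacolatoboryl)gallocatechin]-(4α→8)-[3,5,7,3',4'-penta-O-benzylcatechin]-(4β→8)-[3,5,7,3',4'-penta-O-benzyl-ent-catechin], via o-quinone methide 21 (not isolated)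
Conditions: 3,3'-bis(2,4,6-triisopropylphenyl)-1,1'-binaphthyl-2,2'-diyl hydrogen phosphate (10 mol %, as the single enantiomer that leads to 22), 17 (3 equiv), 5 Å molecular sieves, PhMe, 0 °C → rt
Reagents that add atoms: none
Why: Proposed new method: the chiral phosphoric acid dehydrates benzhydrol 20 to the ion-paired (E)-o-quinone methide 21, whose electron-poor heterodiene O=C8a–C4a=C4 undergoes an inverse-electron-demand hetero-Diels–Alder reaction with the electron-rich alkene of 17, C4 bonding to the boron-bearing carbon and the carbonyl oxygen to the benzylic carbon in a concerted but asynchronous transition state. The closest known reaction type is the Brønsted-acid-catalysed [4+2] cycloaddition of o-quinone methides generated from o-hydroxybenzhydrols with trans-β-substituted styrenes, which gives 2,3-trans-2,4-cis chromans; new here is an alkenylboronate as dienophile, with boron as a retentively oxidisable stand-in for the C3 hydroxyl. Ring C of the gallocatechin unit closes by [4+2] cycloaddition (O1–C2 and C3–C4 formed together; in the stepwise limit a six-membered capture of the C2 benzylic cation by the phenol oxygen). C2 and C3 come out trans because the (E)-alkene adds suprafacially, C4 comes out cis to the C2 aryl and trans to boron because the ring-B aryl lies endo to a diene whose methide aryl is outside, and the absolute sense (which face of C4 is attacked) is set by the chiral phosphate bound to the quinone methide oxygen. The step needs regioselectivity (boron at C3), which the substrate secures because positive charge at C2 is stabilised by the 3,4,5-tris(benzyloxy)phenyl ring whereas charge at C3 would sit next to the empty boron orbital, and chemoselectivity against ipso alkenyl transfer from boron, which the non-exchanging, weakly Lewis acidic pinacol ester secures.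

Step 14
Reactants: 22 3β-boryl trimer
Product: 23 [5,7,3',4',5'-penta-O-benzylgallocatechin]-(4α→8)-[3,5,7,3',4'-penta-O-benzylcatechin]-(4β→8)-[3,5,7,3',4'-penta-O-benzyl-ent-catechin]
Conditions: H2O2 (30 % aq), NaOH, THF, 0 °C → rt
Reagents that add atoms: hydrogen peroxide, OO
Why: oxidation of an alkylboronate by hydroperoxide (1,2-metallate shift) proceeds with retention, as in hydroboration–oxidation routes to flavan-3-ols, so the 3-hydroxyl is β.

Step 15
Reactants: 23 pentadeca-O-benzyl trimer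
Product: 24 gallocatechin-(4α→8)-catechin-(4β→8)-ent-catechin (CNP0155646.2)
Conditions: H2 (1 atm), Pd(OH)2/C, THF/MeOH/H2O, rt
Reagents that add atoms: none
Why: catalytic hydrogenolysis cleaves all fifteen benzyl ethers and should leave the C–O and C–C bonds of the flavan skeleton and every stereocentre intact.

**Compound list**

1 | (−)-catechin (ent-catechin, 2S,3R) | Oc1cc(O)c2c(c1)O[C@@H](c1ccc(O)c(O)c1)[C@H](O)C2 | starting material
2 | 5,7,3',4'-tetra-O-benzyl-ent-catechin | c1c(OCc3ccccc3)cc(OCc3ccccc3)c2c1O[C@@H](c1ccc(OCc3ccccc3)c(OCc3ccccc3)c1)[C@H](O)C2 | intermediate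
3 | 3,5,7,3',4'-penta-O-benzyl-ent-catechin | c1c(OCc3ccccc3)cc(OCc3ccccc3)c2c1O[C@@H](c1ccc(OCc3ccccc3)c(OCc3ccccc3)c1)[C@H](OCc3ccccc3)C2 | intermediate
4 | (−)-epicatechin (2R,3R) | Oc1cc(O)c2c(c1)O[C@H](c1ccc(O)c(O)c1)[C@H](O)C2 | starting material
5 | 5,7,3',4'-tetra-O-benzylepicatechin | c1c(OCc3ccccc3)cc(OCc3ccccc3)c2c1O[C@H](c1ccc(OCc3ccccc3)c(OCc3ccccc3)c1)[C@H](O)C2 | intermediate
6 | 8-bromo-5,7,3',4'-tetra-O-benzylepicatechin | Brc1c(OCc3ccccc3)cc(OCc3ccccc3)c2c1O[C@H](c1ccc(OCc3ccccc3)c(OCc3ccccc3)c1)[C@H](O)C2 | intermediate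
7 | 8-bromo-5,7,3',4'-tetra-O-benzyl-4β-(2-ethoxyethoxy)epicatechin (3,4-trans) | Brc1c(OCc3ccccc3)cc(OCc3ccccc3)c2c1O[C@H](c1ccc(OCc3ccccc3)c(OCc3ccccc3)c1)[C@H](O)[C@H]2OCCOCC | intermediate
8 | [8-bromo-5,7,3',4'-tetra-O-benzylepicatechin]-(4β→8)-[3,5,7,3',4'-penta-O-benzyl-ent-catechin], upper 3α-OH free | Brc1c(OCc3ccccc3)cc(OCc3ccccc3)c2c1O[C@H](c1ccc(OCc3ccccc3)c(OCc3ccccc3)c1)[C@H](O)[C@H]2c1c(OCc3ccccc3)cc(OCc3ccccc3)c2c1O[C@@H](c1ccc(OCc3ccccc3)c(OCc3ccccc3)c1)[C@H](OCc3ccccc3)C2 | intermediate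
9 | upper-unit 3-ketone of 8 (2α-aryl, 4β-aryl flavan-3-one) | Brc1c(OCc3ccccc3)cc(OCc3ccccc3)c2c1O[C@H](c1ccc(OCc3ccccc3)c(OCc3ccccc3)c1)C(=O)[C@H]2c1c(OCc3ccccc3)cc(OCc3ccccc3)c2c1O[C@@H](c1ccc(OCc3ccccc3)c(OCc3ccccc3)c1)[C@H](OCc3ccccc3)C2 | intermediate
10 | [8-bromo-5,7,3',4'-tetra-O-benzylcatechin]-(4β→8)-[3,5,7,3',4'-penta-O-benzyl-ent-catechin], upper unit 2,3-trans-3,4-cis, 3β-OH free | Brc1c(OCc3ccccc3)cc(OCc3ccccc3)c2c1O[C@H](c1ccc(OCc3ccccc3)c(OCc3ccccc3)c1)[C@@H](O)[C@H]2c1c(OCc3ccccc3)cc(OCc3ccccc3)c2c1O[C@@H](c1ccc(OCc3ccccc3)c(OCc3ccccc3)c1)[C@H](OCc3ccccc3)C2 | intermediate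
11 | [8-bromo-3,5,7,3',4'-penta-O-benzylcatechin]-(4β→8)-[3,5,7,3',4'-penta-O-benzyl-ent-catechin] | Brc1c(OCc3ccccc3)cc(OCc3ccccc3)c2c1O[C@H](c1ccc(OCc3ccccc3)c(OCc3ccccc3)c1)[C@@H](OCc3ccccc3)[C@H]2c1c(OCc3ccccc3)cc(OCc3ccccc3)c2c1O[C@@H](c1ccc(OCc3ccccc3)c(OCc3ccccc3)c1)[C@H](OCc3ccccc3)C2 | intermediate
12 | 2,4,6-trihydroxybenzaldehyde | O=Cc1c(O)cc(O)cc1O | starting material
13 | 2,4-bis(benzyloxy)-6-hydroxybenzaldehyde | O=Cc1c(O)cc(OCc2ccccc2)cc1OCc1ccccc1 | intermediate
14 | 3,4,5-tris(benzyloxy)benzaldehyde | O=Cc1cc(OCc2ccccc2)c(OCc2ccccc2)c(OCc2ccccc2)c1 | starting material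
15 | bis[(pinacolato)boryl]methane | CC1(C)OB(CB2OC(C)(C)C(C)(C)O2)OC1(C)C | starting material
16 | lithiated bis[(pinacolato)boryl]methane | [Li]C(B1OC(C)(C)C(C)(C)O1)B1OC(C)(C)C(C)(C)O1 | intermediate (not isolated)
17 | pinacol (E)-2-[3,4,5-tris(benzyloxy)phenyl]ethenylboronate | CC1(C)OB(/C=C/c2cc(OCc3ccccc3)c(OCc3ccccc3)c(OCc3ccccc3)c2)OC1(C)C | intermediate
18 | 8-lithio derivative of 11 | [Li]c1c(OCc3ccccc3)cc(OCc3ccccc3)c2c1O[C@H](c1ccc(OCc3ccccc3)c(OCc3ccccc3)c1)[C@@H](OCc3ccccc3)[C@H]2c1c(OCc3ccccc3)cc(OCc3ccccc3)c2c1O[C@@H](c1ccc(OCc3ccccc3)c(OCc3ccccc3)c1)[C@H](OCc3ccccc3)C2 | intermediate (not isolated)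
19 | sodium 3,5-bis(benzyloxy)-2-formylphenoxide | [Na+].[O-]c1cc(OCc2ccccc2)cc(OCc2ccccc2)c1C=O | intermediate (not isolated)
20 | o-hydroxybenzhydrol: decabenzyl dimer carrying CH(OH)[2,4-bis(benzyloxy)-6-hydroxyphenyl] at C8 of the catechin unit, carbinol epimers | OC(c1c(O)cc(OCc3ccccc3)cc1OCc3ccccc3)c1c(OCc3ccccc3)cc(OCc3ccccc3)c2c1O[C@H](c1ccc(OCc3ccccc3)c(OCc3ccccc3)c1)[C@@H](OCc3ccccc3)[C@H]2c1c(OCc3ccccc3)cc(OCc3ccccc3)c2c1O[C@@H](c1ccc(OCc3ccccc3)c(OCc3ccccc3)c1)[C@H](OCc3ccccc3)C2 | intermediate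
21 | (E)-o-quinone methide: 3,5-bis(benzyloxy)-6-(arylmethylidene)cyclohexa-2,4-dien-1-one, aryl = C8 of the decabenzyl dimer, anti to the carbonyl | O=C1C=C(OCc3ccccc3)C=C(OCc3ccccc3)/C1=C\c1c(OCc3ccccc3)cc(OCc3ccccc3)c2c1O[C@H](c1ccc(OCc3ccccc3)c(OCc3ccccc3)c1)[C@@H](OCc3ccccc3)[C@H]2c1c(OCc3ccccc3)cc(OCc3ccccc3)c2c1O[C@@H](c1ccc(OCc3ccccc3)c(OCc3ccccc3)c1)[C@H](OCc3ccccc3)C2 | intermediate (not isolated)
22 | [5,7,3',4',5'-penta-O-benzyl-3-deoxy-3β-(pinacolatoboryl)gallocatechin]-(4α→8)-[penta-O-benzylcatechin]-(4β→8)-[penta-O-benzyl-ent-catechin]; upper unit 2α-aryl, 3β-boryl, 4α-aryl | c1ccccc1COc1cc(OCc3ccccc3)c2c(c1)O[C@H](c1cc(OCc3ccccc3)c(OCc3ccccc3)c(OCc3ccccc3)c1)[C@@H](B3OC(C)(C)C(C)(C)O3)[C@@H]2c1c(OCc3ccccc3)cc(OCc3ccccc3)c2c1O[C@H](c1ccc(OCc3ccccc3)c(OCc3ccccc3)c1)[C@@H](OCc3ccccc3)[C@H]2c1c(OCc3ccccc3)cc(OCc3ccccc3)c2c1O[C@@H](c1ccc(OCc3ccccc3)c(OCc3ccccc3)c1)[C@H](OCc3ccccc3)C2 | intermediate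
23 | [5,7,3',4',5'-penta-O-benzylgallocatechin]-(4α→8)-[penta-O-benzylcatechin]-(4β→8)-[penta-O-benzyl-ent-catechin], upper 3β-OH free | c1ccccc1COc1cc(OCc3ccccc3)c2c(c1)O[C@H](c1cc(OCc3ccccc3)c(OCc3ccccc3)c(OCc3ccccc3)c1)[C@@H](O)[C@@H]2c1c(OCc3ccccc3)cc(OCc3ccccc3)c2c1O[C@H](c1ccc(OCc3ccccc3)c(OCc3ccccc3)c1)[C@@H](OCc3ccccc3)[C@H]2c1c(OCc3ccccc3)cc(OCc3ccccc3)c2c1O[C@@H](c1ccc(OCc3ccccc3)c(OCc3ccccc3)c1)[C@H](OCc3ccccc3)C2 | intermediate
24 | gallocatechin-(4α→8)-catechin-(4β→8)-ent-catechin (CNP0155646.2) | Oc1cc(O)c2c(c1)O[C@H](c1cc(O)c(O)c(O)c1)[C@@H](O)[C@@H]2c1c(O)cc(O)c2c1O[C@H](c1ccc(O)c(O)c1)[C@@H](O)[C@H]2c1c(O)cc(O)c2c1O[C@@H](c1ccc(O)c(O)c1)[C@H](O)C2 | target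

**Step count**

Total steps: 15. Longest linear sequence: 11 steps (steps 3–9 and 12–15, from (−)-epicatechin).

**Steps most likely to fail**

Step 13. The stabilised quinone methide may react too slowly with the boron-substituted alkene. The C2 cation may lose boron (ipso alkenyl transfer) instead of closing the ring. The acid may also fail to control the face of C4 or the endo orientation on so large a substrate; the two facial isomers are diastereomers and should be separable. The fallback uses known chemistry, sets out from 14 and 20, and comes back at 23. Aldehyde 14 is homologated with dimethyl (1-diazo-2-oxopropyl)phosphonate and K2CO3 in MeOH (Seyferth–Gilbert reaction, Ohira–Bestmann variant) to 3,4,5-tris(benzyloxy)phenylacetylene F1. Acid-promoted annulation of 20 (through 21) with F1, the known route from o-quinone methides and arylacetylenes to 4-aryl-4H-chromenes, should give the flav-2-ene trimer F2, in which C4 is the only new centre. Hydroboration of the enol ether double bond of F2 with BH3·SMe2 anti to the C4 aryl group gives the 3-boryl flavan F3. Oxidation in the same flask (H2O2, NaOH) gives 23, with C2 and C3 fixed by syn addition.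

Step 12. The hindered aryllithium may add slowly to the deactivated phenoxide aldehyde, so that protonation (loss of the bromine handle) competes, and the very ionisable carbinol may decompose on isolation. The fallback sets out from 18 and comes back at 21. The aryllithium 18 is quenched with DMF to give the 8-formyl dimer F4. Condensation of F4 with purchased 3,5-bis(benzyloxy)phenol and PhB(OH)2 (cat. propionic acid, PhMe, reflux, water removal), the boronic-acid-templated ortho-specific hydroxyalkylation of phenols, gives the 2-phenyl-4H-1,3,2-benzodioxaborin F5. This is a bench-stable precursor that releases 21 under the acid of step 13, if necessary with gentle heating.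

Step 14. The boron ate complex may fragment by anti-elimination of the ring oxygen O1 (ring C opens), or oxidation may stall at the hindered secondary boronate. The fallback makes the elimination the intended reaction, sets out from 22 and comes back at 23. Aqueous NaOH in THF without peroxide drives the elimination to the (E)-allylphenol F6, with C4 untouched. Shi epoxidation with the L-fructose-derived ketone (1,2:4,5-di-O-isopropylidene-β-L-erythro-2,3-hexodiulo-2,6-pyranose), KHSO5 and K2CO3 in MeCN/dimethoxymethane/H2O gives the trans-epoxide F7. The neighbouring phenol opens F7 at the benzylic carbon with inversion (6-endo) to give the 2,3-trans alcohol 23.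

Further compounds
F1 | step 13 | 3,4,5-tris(benzyloxy)phenylacetylene | C#Cc1cc(OCc2ccccc2)c(OCc2ccccc2)c(OCc2ccccc2)c1
F2 | step 13 | flav-2-ene trimer: upper unit 5,7-bis(benzyloxy)-2-[3,4,5-tris(benzyloxy)phenyl]-4H-chromene with C4 (α) bonded to C8 of the decabenzyl dimer | c1ccccc1COc1cc(OCc3ccccc3)c2c(c1)OC(c1cc(OCc3ccccc3)c(OCc3ccccc3)c(OCc3ccccc3)c1)=C[C@@H]2c1c(OCc3ccccc3)cc(OCc3ccccc3)c2c1O[C@H](c1ccc(OCc3ccccc3)c(OCc3ccccc3)c1)[C@@H](OCc3ccccc3)[C@H]2c1c(OCc3ccccc3)cc(OCc3ccccc3)c2c1O[C@@H](c1ccc(OCc3ccccc3)c(OCc3ccccc3)c1)[C@H](OCc3ccccc3)C2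
F3 | step 13 | 3β-boranyl analogue of 22 (BH2 in place of the pinacolatoboryl group; not isolated) | c1ccccc1COc1cc(OCc3ccccc3)c2c(c1)O[C@H](c1cc(OCc3ccccc3)c(OCc3ccccc3)c(OCc3ccccc3)c1)[C@@H]([BH2])[C@@H]2c1c(OCc3ccccc3)cc(OCc3ccccc3)c2c1O[C@H](c1ccc(OCc3ccccc3)c(OCc3ccccc3)c1)[C@@H](OCc3ccccc3)[C@H]2c1c(OCc3ccccc3)cc(OCc3ccccc3)c2c1O[C@@H](c1ccc(OCc3ccccc3)c(OCc3ccccc3)c1)[C@H](OCc3ccccc3)C2
F4 | step 12 | 8-formyl analogue of 11 (CHO in place of Br) | O=Cc1c(OCc3ccccc3)cc(OCc3ccccc3)c2c1O[C@H](c1ccc(OCc3ccccc3)c(OCc3ccccc3)c1)[C@@H](OCc3ccccc3)[C@H]2c1c(OCc3ccccc3)cc(OCc3ccccc3)c2c1O[C@@H](c1ccc(OCc3ccccc3)c(OCc3ccccc3)c1)[C@H](OCc3ccccc3)C2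
F5 | step 12 | 5,7-bis(benzyloxy)-2-phenyl-4H-1,3,2-benzodioxaborin carrying the decabenzyl dimer (through C8 of its catechin unit) at C4, both C4 epimers | c1ccccc1B1Oc2cc(OCc3ccccc3)cc(OCc3ccccc3)c2C(O1)c1c(OCc3ccccc3)cc(OCc3ccccc3)c2c1O[C@H](c1ccc(OCc3ccccc3)c(OCc3ccccc3)c1)[C@@H](OCc3ccccc3)[C@H]2c1c(OCc3ccccc3)cc(OCc3ccccc3)c2c1O[C@@H](c1ccc(OCc3ccccc3)c(OCc3ccccc3)c1)[C@H](OCc3ccccc3)C2
F6 | step 14 | (E)-allylphenol: 3,5-bis(benzyloxy)-2-{1-(dimer-C8-yl)-3-[3,4,5-tris(benzyloxy)phenyl]prop-2-enyl}phenol, the CH centre configured as C4 of the target | Oc1cc(OCc3ccccc3)cc(OCc3ccccc3)c1[C@H](/C=C/c1cc(OCc3ccccc3)c(OCc3ccccc3)c(OCc3ccccc3)c1)c1c(OCc3ccccc3)cc(OCc3ccccc3)c2c1O[C@H](c1ccc(OCc3ccccc3)c(OCc3ccccc3)c1)[C@@H](OCc3ccccc3)[C@H]2c1c(OCc3ccccc3)cc(OCc3ccccc3)c2c1O[C@@H](c1ccc(OCc3ccccc3)c(OCc3ccccc3)c1)[C@H](OCc3ccccc3)C2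
F7 | step 14 | trans-epoxide of F6 (not isolated) | Oc1cc(OCc3ccccc3)cc(OCc3ccccc3)c1[C@H]([C@@H]1O[C@H]1c1cc(OCc3ccccc3)c(OCc3ccccc3)c(OCc3ccccc3)c1)c1c(OCc3ccccc3)cc(OCc3ccccc3)c2c1O[C@H](c1ccc(OCc3ccccc3)c(OCc3ccccc3)c1)[C@@H](OCc3ccccc3)[C@H]2c1c(OCc3ccccc3)cc(OCc3ccccc3)c2c1O[C@@H](c1ccc(OCc3ccccc3)c(OCc3ccccc3)c1)[C@H](OCc3ccccc3)C2
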